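The depside is cut at its ester into a ring A phenol and a ring B acid, and ring B is then opened across C1–C2 and C5–C6. One (4+2) cycloaddition–aromatisation between a ketene-acetal silyl enol ether diene and a propyl-substituted ynoate builds the whole benzene ring. It delivers the C2 methoxy and the C4 hydroxyl of ring B already differentiated, with the carboxyl carbon on C1 and propyl on C6, so no selective O-methylation of a resorcylate at its chelated oxygen is needed. The precursors are 1,1-dimethoxy-3-(trimethylsilyloxy)buta-1,3-diene and methyl hex-2-ynoate. Ring A comes from a symmetric trimethoxyarene whose acetyl group then differentiates the three hydroxyls.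

Key step: step 4

Remark: the target has no stereocentre; methyl hex-2-ynoate, pentylzinc bromide (THF solution) and 5-bromo-1,2,3-trimethoxybenzene are taken as purchased, and the chelated 2-hydroxyl of ring A is deliberately left unprotected.

Step 1
Reactants: 1 acetyl chloride; 2 1,1-dichloroethene
Product: 4 4,4-dichlorobut-3-en-2-one, via 4,4,4-trichlorobutan-2-one 3 (not isolated)
Conditions: AlCl3, CH2Cl2, 0 °C → rt; ice/aq. HCl; steam distillation (−HCl)
Reagents that add atoms: none
Why: Friedel–Crafts-type acylation of the alkene puts the acylium ion on the CH2 terminus, chloride capture gives the trichloro ketone 3, and its acidic α-hydrogen is then lost with chloride to give the conjugated dichlorovinyl ketone.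

Step 2
Reactants: 4 4,4-dichlorobut-3-en-2-one
Product: 5 4,4-dimethoxybut-3-en-2-one
Conditions: NaOMe (2.2 equiv), MeOH, 0 °C → rt
Reagents that add atoms: sodium methoxide, [Na+].[O-]C
Why: Two successive addition–elimination steps (nucleophilic vinylic substitution) at the β-carbon of the enone should replace both chlorides by methoxide and give the push–pull ketene acetal.

Step 3
Reactants: 5 4,4-dimethoxybut-3-en-2-one
Product: 6 1,1-dimethoxy-3-(trimethylsilyloxy)buta-1,3-diene
Conditions: TMSCl, Et3N, ZnCl2 (cat.), toluene, rt → 40 °C; filtration, distillation under Ar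
Reagents that add atoms: chlorotrimethylsilane, C[Si](C)(C)Cl
Why: Silyl enol ether formation by soft enolisation can only involve the methyl group of the ketone, so O-silylation should give the cross-conjugated diene as a single regioisomer.

Step 4
Reactants: 6 1,1-dimethoxy-3-(trimethylsilyloxy)buta-1,3-diene; 7 methyl hex-2-ynoate
Product: 10 methyl 4-hydroxy-2-methoxy-6-propylbenzoate, via cyclohexadiene cycloadduct 8 (not isolated), via aryl trimethylsilyl ether 9 (not isolated)
Conditions: neat, excess 6, 120 °C, sealed tube, Ar; then 1 M HCl, THF, rt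
Reagents that add atoms: none
Why: Diene 6 (electron-rich) and ynoate 7 (electron-poor) should undergo a thermal Diels–Alder reaction of normal electron demand in which both bonds form in one step but to unequal extents, the closest known reaction type being the benzannulation of 1,1-dialkoxy-3-silyloxybutadienes with acetylenic esters to resorcinol monoethers. Ring B is closed by this intermolecular (4+2) cycloaddition itself, with C5–C6 (diene CH2 to the propyl-bearing alkyne carbon) forming ahead of C1–C2 (acetal carbon to the ester-bearing alkyne carbon), which leaves the 1,4-cyclohexadiene 8. A 1,4-elimination of methanol (one acetal methoxy group plus a hydrogen of the ring CH2) should aromatise 8 to the silyl ether 9, and dilute acid then frees the C4 phenol while the second methoxy group stays on C2. No stereocentre is formed, because the only sp3 ring carbons of 8 are the acetal carbon and a CH2 group. The selectivity required is regiochemical and is secured by the polarisation of the diene, whose three oxygen donors place the largest HOMO coefficient on the terminal CH2, so that it bonds to the β-carbon of the ynoate where the LUMO coefficient is largest. Since the propyl group lowers the reactivity of the alkyne, an excess of diene and long heating without solvent are planned.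

Step 5
Reactants: 10 methyl 4-hydroxy-2-methoxy-6-propylbenzoate
Product: 11 methyl 4-(benzyloxy)-2-methoxy-6-propylbenzoate
Conditions: BnBr, K2CO3, acetone, reflux
Reagents that add atoms: benzyl bromide, BrCc1ccccc1
Why: Williamson ether synthesis on the single, unhindered phenol para to the ester should proceed cleanly.

Step 6
Reactants: 11 methyl 4-(benzyloxy)-2-methoxy-6-propylbenzoate
Product: 12 4-(benzyloxy)-2-methoxy-6-propylbenzoic acid
Conditions: KOH, aq. DMSO, 90 °C; then cold aq. HCl
Reagents that add atoms: potassium hydroxide, [K+].[OH-]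
Why: Saponification of the doubly ortho-substituted benzoate needs the poorly solvated hydroxide of aqueous DMSO, conditions to which the benzyl and methyl aryl ethers are inert, and cold acidification avoids decarboxylation of the electron-rich acid.

Step 7
Reactants: 13 5-bromo-1,2,3-trimethoxybenzene; 14 pentylzinc bromide
Product: 15 1,2,3-trimethoxy-5-pentylbenzene
Conditions: PdCl2(dppf) (cat.), THF, 60 °C
Reagents that add atoms: none
Why: Negishi cross-coupling of a primary alkylzinc halide with an aryl bromide is reliable with the wide-bite-angle dppf ligand, which favours reductive elimination over β-hydride elimination.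

Step 8
Reactants: 15 1,2,3-trimethoxy-5-pentylbenzene; 1 acetyl chloride
Product: 16 1-(2,3,4-trimethoxy-6-pentylphenyl)ethanone
Conditions: AlCl3 (1.1 equiv), CH2Cl2, −10 → 0 °C
Reagents that add atoms: none
Why: Friedel–Crafts acylation can only occur at the two open ring positions, which are equivalent by symmetry and each ortho and para to a methoxy group, so one ketone should result; partial loss of the methyl group next to the new ketone would be harmless because step 9 removes all three.

Step 9
Reactants: 16 1-(2,3,4-trimethoxy-6-pentylphenyl)ethanone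
Product: 17 1-(2,3,4-trihydroxy-6-pentylphenyl)ethanone
Conditions: BBr3 (excess), CH2Cl2, −78 °C → rt; then H2O
Reagents that add atoms: none
Why: Lewis-acid ether cleavage with BBr3 (bromide attack on the methyl group of each boron-complexed aryl ether) should free all three phenols without touching the aryl ketone.

Step 10
Reactants: 17 1-(2,3,4-trihydroxy-6-pentylphenyl)ethanone
Product: 18 1-[4-(benzyloxy)-2,3-dihydroxy-6-pentylphenyl]ethanone
Conditions: BnBr (1.05 equiv), NaHCO3, DMF, 40 °C, Ar
Reagents that add atoms: benzyl bromide, BrCc1ccccc1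
Why: In this Williamson etherification under weak base the 4-hydroxyl, para to the acetyl group, is the most acidic and least hindered, whereas the 2-hydroxyl is held in a hydrogen bond to the ketone and the 3-hydroxyl is flanked on both sides, so one equivalent of benzyl bromide should alkylate O4 first.

Step 11
Reactants: 12 4-(benzyloxy)-2-methoxy-6-propylbenzoic acid; 18 1-[4-(benzyloxy)-2,3-dihydroxy-6-pentylphenyl]ethanone
Product: 20 3-acetyl-6-(benzyloxy)-2-hydroxy-4-pentylphenyl 4-(benzyloxy)-2-methoxy-6-propylbenzoate, via mixed trifluoroacetic anhydride 19 (not isolated)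
Conditions: (CF3CO)2O, toluene, 0 °C → rt
Reagents that add atoms: none
Why: Trifluoroacetic anhydride-mediated esterification, the standard depside coupling, turns the hindered acid into a mixed anhydride that ionises readily to a stabilised acylium ion, and this should be captured by the free 3-hydroxyl while the ketone-chelated 2-hydroxyl stays unreactive, as chelated hydroxyls do in acylations of this type.

Step 12
Reactants: 20 3-acetyl-6-(benzyloxy)-2-hydroxy-4-pentylphenyl 4-(benzyloxy)-2-methoxy-6-propylbenzoate
Product: 21 3-acetyl-2,6-dihydroxy-4-pentylphenyl 4-hydroxy-2-methoxy-6-propylbenzoate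
Conditions: H2 (1 atm), 10% Pd/C, EtOAc, rt
Reagents that add atoms: none
Why: Catalytic hydrogenolysis should cleave both benzyl aryl ethers under neutral conditions that leave the aryl ester, the methyl ether and the hindered, hydrogen-bonded aryl ketone intact and give no opening for acyl migration.

Compound list
1 | acetyl chloride | CC(Cl)=O | starting material
2 | 1,1-dichloroethene | C=C(Cl)Cl | starting material
3 | 4,4,4-trichlorobutan-2-one | CC(=O)CC(Cl)(Cl)Cl | intermediate (not isolated)
4 | 4,4-dichlorobut-3-en-2-one | CC(=O)C=C(Cl)Cl | intermediate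
5 | 4,4-dimethoxybut-3-en-2-one | CC(=O)C=C(OC)OC | intermediate
6 | 1,1-dimethoxy-3-(trimethylsilyloxy)buta-1,3-diene | COC(OC)=CC(=C)O[Si](C)(C)C | intermediate
7 | methyl hex-2-ynoate | CCCC#CC(=O)OC | starting material
8 | methyl 6,6-dimethoxy-2-propyl-4-(trimethylsilyloxy)cyclohexa-1,4-diene-1-carboxylate | COC(=O)C1=C(CCC)CC(O[Si](C)(C)C)=CC1(OC)OC | intermediate (not isolated)
9 | methyl 2-methoxy-6-propyl-4-(trimethylsilyloxy)benzoate | CCCc1cc(O[Si](C)(C)C)cc(OC)c1C(=O)OC | intermediate (not isolated)
10 | methyl 4-hydroxy-2-methoxy-6-propylbenzoate | CCCc1cc(O)cc(OC)c1C(=O)OC | intermediate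
11 | methyl 4-(benzyloxy)-2-methoxy-6-propylbenzoate | CCCc1cc(OCc2ccccc2)cc(OC)c1C(=O)OC | intermediate
12 | 4-(benzyloxy)-2-methoxy-6-propylbenzoic acid | CCCc1cc(OCc2ccccc2)cc(OC)c1C(=O)O | intermediate
13 | 5-bromo-1,2,3-trimethoxybenzene | COc1cc(Br)cc(OC)c1OC | starting material
14 | pentylzinc bromide | CCCCC[Zn]Br | starting material
15 | 1,2,3-trimethoxy-5-pentylbenzene | CCCCCc1cc(OC)c(OC)c(OC)c1 | intermediate
16 | 1-(2,3,4-trimethoxy-6-pentylphenyl)ethanone | CCCCCc1cc(OC)c(OC)c(OC)c1C(C)=O | intermediate
17 | 1-(2,3,4-trihydroxy-6-pentylphenyl)ethanone | CCCCCc1cc(O)c(O)c(O)c1C(C)=O | intermediate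
18 | 1-[4-(benzyloxy)-2,3-dihydroxy-6-pentylphenyl]ethanone | CCCCCc1cc(OCc2ccccc2)c(O)c(O)c1C(C)=O | intermediate
19 | 4-(benzyloxy)-2-methoxy-6-propylbenzoic trifluoroacetic anhydride | CCCc1cc(OCc2ccccc2)cc(OC)c1C(=O)OC(=O)C(F)(F)F | intermediate (not isolated)
20 | 3-acetyl-6-(benzyloxy)-2-hydroxy-4-pentylphenyl 4-(benzyloxy)-2-methoxy-6-propylbenzoate | CCCCCc1cc(OCc2ccccc2)c(OC(=O)c2c(CCC)cc(OCc3ccccc3)cc2OC)c(O)c1C(C)=O | intermediate
21 | 3-acetyl-2,6-dihydroxy-4-pentylphenyl 4-hydroxy-2-methoxy-6-propylbenzoate | CCCCCc1cc(O)c(OC(=O)c2c(CCC)cc(O)cc2OC)c(O)c1C(C)=O | target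

Total step count: 12 (convergent). Longest linear sequence: 8 steps (steps 1, 2, 3, 4, 5, 6, 11, 12); the ring A branch (steps 7 to 10) joins at step 11.

Steps most likely to fail

Step 4. The cycloaddition to the β-alkyl ynoate may be slower than thermal or hydrolytic decomposition of the diene, or methanol loss may stay incomplete and give mixtures. The fallback sets out from 7 and comes back at 11, building ring B by condensation instead of cycloaddition. Conjugate addition of the sodium enolate of methyl acetoacetate to 7, followed in the same pot by Claisen ring closure and tautomerisation (NaOMe, MeOH, reflux), should give methyl 2,4-dihydroxy-6-propylbenzoate F1. Benzylation of its non-chelated 4-hydroxyl (BnBr, K2CO3, acetone) should give methyl 4-(benzyloxy)-2-hydroxy-6-propylbenzoate F2. Methylation of the remaining chelated hydroxyl under forcing conditions (MeI, K2CO3, DMF, 60 °C) then gives 11.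

Step 11. Acylation may stall because acid and phenol are both crowded, or the acyl group may also reach the chelated 2-hydroxyl and give mixtures. The fallback sets out from 18 (with 12) and comes back at 21, leaving only one free hydroxyl on ring A at the coupling stage.
- Selective protection of the non-chelated 3-hydroxyl (MOMCl, i-Pr2NEt, CH2Cl2, 0 °C) should give 1-[4-(benzyloxy)-2-hydroxy-3-(methoxymethoxy)-6-pentylphenyl]ethanone F3.
- Forced benzylation of the chelated hydroxyl (BnBr, K2CO3, DMF, 70 °C) should give 1-[2,4-bis(benzyloxy)-3-(methoxymethoxy)-6-pentylphenyl]ethanone F4.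
- Acetal cleavage (HCl, MeOH, 50 °C) should give 1-[2,4-bis(benzyloxy)-3-hydroxy-6-pentylphenyl]ethanone F5.
- Coupling of F5 with 12 through the mixed anhydride 19 (trifluoroacetic anhydride, toluene) should give 3-acetyl-2,6-bis(benzyloxy)-4-pentylphenyl 4-(benzyloxy)-2-methoxy-6-propylbenzoate F6.
- Hydrogenolysis (H2, Pd/C, EtOAc) then gives 21.

Step 10. Alkylation may run on to the 3-hydroxyl or discriminate poorly between O4 and O3. The fallback sets out from 17 and comes back at 18, using ester reactivity instead of phenoxide reactivity to select O4. Peracetylation (Ac2O, pyridine) should give 1-[2,3,4-tris(acetyloxy)-6-pentylphenyl]ethanone F7. The acetate para to the ketone is the most labile, so one-pot deacetylation–benzylation (BnBr, K2CO3, acetone, reflux) should give 1-[2,3-bis(acetyloxy)-4-(benzyloxy)-6-pentylphenyl]ethanone F8. Methanolysis of the two remaining acetates (K2CO3, MeOH, rt, Ar) then gives 18.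

Further compounds
F1 | step 4 | methyl 2,4-dihydroxy-6-propylbenzoate | CCCc1cc(O)cc(O)c1C(=O)OC
F2 | step 4 | methyl 4-(benzyloxy)-2-hydroxy-6-propylbenzoate | CCCc1cc(OCc2ccccc2)cc(O)c1C(=O)OC
F3 | step 11 | 1-[4-(benzyloxy)-2-hydroxy-3-(methoxymethoxy)-6-pentylphenyl]ethanone | CCCCCc1cc(OCc2ccccc2)c(OCOC)c(O)c1C(C)=O
F4 | step 11 | 1-[2,4-bis(benzyloxy)-3-(methoxymethoxy)-6-pentylphenyl]ethanone | CCCCCc1cc(OCc2ccccc2)c(OCOC)c(OCc2ccccc2)c1C(C)=O
F5 | step 11 | 1-[2,4-bis(benzyloxy)-3-hydroxy-6-pentylphenyl]ethanone | CCCCCc1cc(OCc2ccccc2)c(O)c(OCc2ccccc2)c1C(C)=O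
F6 | step 11 | 3-acetyl-2,6-bis(benzyloxy)-4-pentylphenyl 4-(benzyloxy)-2-methoxy-6-propylbenzoate | CCCCCc1cc(OCc2ccccc2)c(OC(=O)c2c(CCC)cc(OCc3ccccc3)cc2OC)c(OCc2ccccc2)c1C(C)=O
F7 | step 10 | 1-[2,3,4-tris(acetyloxy)-6-pentylphenyl]ethanone | CCCCCc1cc(OC(C)=O)c(OC(C)=O)c(OC(C)=O)c1C(C)=O
F8 | step 10 | 1-[2,3-bis(acetyloxy)-4-(benzyloxy)-6-pentylphenyl]ethanone | CCCCCc1cc(OCc2ccccc2)c(OC(C)=O)c(OC(C)=O)c1C(C)=O
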